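**Retrosynthetic overview**

1. Labels: ring A is the lactone O1–C2(=O)–C3–C4–C5; the chain leaves C3 as C1′H=, C2′H2, C3′H(OAc), C4′(CH3)=C5′H, C6′H2, C7′H2, C8′(CH3)=C9′H, C10′H2–O. The strategy rests on C4 (OH) and C5 (O1, isobutenyl): two adjacent, trans, oxygen-bearing carbons between the exocyclic E alkene C3=C1′ and the isobutenyl group. This is the pattern a γ-oxygenated allylboron unit leaves when it adds to 3-methylbut-2-enal and its double bond moves to C3=C1′.
2. Disconnections, last to first: the C10′–O angelate ester; the O1–C2 lactone bond (ring A, the only ring, closed after the key step); the C4–C5 bond, by allylboration of prenal with an α-chiral γ-silyloxy 2-(methoxycarbonyl)allyl pinacol boronate carrying boron on C1′.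
3. That boronate: C1′–B by copper-catalysed asymmetric conjugate borylation of a 2-(hydroxymethyl)alk-2-enoate, then oxidation to the α-formyl ester and O-silylation of its lithium chelate, which holds the enol oxygen cis to the ester and trans to C1′.
4. The enoate: C3=C1′ by cross-metathesis of a homoallylic acetate with methyl 2-(hydroxymethyl)acrylate; the acetate from nerol by silylation, SeO2 oxidation, asymmetric allylation (C3′) and acetylation.

Key step: step 9

Remarks on the chemistry (assumptions)
- An enol ether oxygen introduced by alkoxide loss from an acetal next to the ester would be expected to end trans to the ester, that is cis to C1′. That geometry gives the syn series, so the oxygen is instead silylated on the lithium chelate of the α-formyl ester and carried as a TBS ether.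
- The angelate is attached last, so that the copper step meets only one conjugated ester; C10′–OH travels as a TBS ether.
- The ferrocenyl bisphosphine of step 6 is defined, for each of the α-substituted enoates 10 and F7, as the hand that gives S at C1′; a trial shows which hand that is.

**Route**

Step 1
Reactants: 1 nerol
Product: 2 neryl TBS ether, tert-butyl{[(2Z)-3,7-dimethylocta-2,6-dien-1-yl]oxy}dimethylsilane
Conditions: TBSCl (1.1 equiv), imidazole (1.5 equiv), CH2Cl2, 0 → 23 °C
Reagents that add atoms: tert-butyldimethylsilyl chloride, CC(C)(C)[Si](C)(C)Cl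
Why: Imidazole-assisted silylation of the primary allylic alcohol masks C10′–OH until step 11 and creates no stereocentre.

Step 2
Reactants: 2 neryl TBS ether
Product: 4 (2E,6Z)-8-[(tert-butyldimethylsilyl)oxy]-2,6-dimethylocta-2,6-dienal, via allylic alcohol 3 (not isolated)
Conditions: SeO2 (0.3 equiv), t-BuOOH (3 equiv), salicylic acid (0.1 equiv), CH2Cl2, 23 °C; silica plug; MnO2 (15 equiv), CH2Cl2, 23 °C
Reagents that add atoms: selenium dioxide, O=[Se]=O; tert-butyl hydroperoxide (terminal oxidant), CC(C)(C)OO
Why: Riley oxidation (ene reaction then [2,3]-sigmatropic shift) should attack the E methyl of the electron-rich terminal alkene, the other alkene being deactivated by its allylic silyloxy group, and MnO2 takes the E allylic alcohol 3 on to the E enal.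

Step 3
Reactants: 4 the enal; 5 allylboronic acid pinacol ester
Product: 7 (4S,5E,9Z)-11-[(tert-butyldimethylsilyl)oxy]-5,9-dimethylundeca-1,5,9-trien-4-ol, via borate ester 6 (not isolated)
Conditions: 5 (1.3 equiv), (S)-TRIP [(S)-3,3′-bis(2,4,6-triisopropylphenyl)-1,1′-binaphthyl-2,2′-diyl hydrogen phosphate] (5 mol %), 4 Å MS, toluene, −30 °C; aq NaHCO3
Reagents that add atoms: none
Why: Chiral phosphoric acid-catalysed allylboration through a chair in which the acid activates the boronate should deliver the allyl group to the Si face of the enal and set C3′ as S; the S acid is chosen because the R acid is known to give R carbinols from aryl and alkenyl aldehydes.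

Step 4
Reactants: 7 the homoallylic alcohol
Product: 8 (4S,5E,9Z)-11-[(tert-butyldimethylsilyl)oxy]-5,9-dimethylundeca-1,5,9-trien-4-yl acetate
Conditions: Ac2O (1.5 equiv), pyridine, DMAP (5 mol %), CH2Cl2, 0 → 23 °C
Reagents that add atoms: acetic anhydride, CC(=O)OC(C)=O
Why: DMAP-catalysed acylation of the secondary allylic alcohol installs the acetate of the target and leaves C3′ untouched.

Step 5
Reactants: 8 the homoallylic acetate; 9 methyl 2-(hydroxymethyl)acrylate
Product: 10 methyl (2E,5S,6E,10Z)-5-acetoxy-12-[(tert-butyldimethylsilyl)oxy]-2-(hydroxymethyl)-6,10-dimethyldodeca-2,6,10-trienoate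
Conditions: 9 (4 equiv), second-generation Hoveyda–Grubbs catalyst (2 × 5 mol %), CH2Cl2, 40 °C
Reagents that add atoms: none
Why: Olefin cross-metathesis between the terminal alkene and the 2-substituted acrylate used in excess should form C3=C1′ with C2′ trans to the ester (the thermodynamic isomer, as with methacrylates), the trisubstituted alkenes staying out of the reaction.

Step 6
Reactants: 10 the enoate; 11 bis(pinacolato)diboron
Product: 12 methyl (3S,5S,6E,10Z)-5-acetoxy-12-[(tert-butyldimethylsilyl)oxy]-2-(hydroxymethyl)-6,10-dimethyl-3-(4,4,5,5-tetramethyl-1,3,2-dioxaborolan-2-yl)dodeca-6,10-dienoate (both epimers at the ester α-carbon)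
Conditions: 11 (1.3 equiv), CuCl (5 mol %), NaOt-Bu (10 mol %), 1-[2-(diphenylphosphino)ferrocenyl]ethyldicyclohexylphosphine (Josiphos, 6 mol %; antipode chosen for S at C1′), MeOH (4 equiv), THF, 0 → 23 °C
Reagents that add atoms: none
Why: Copper-catalysed asymmetric conjugate borylation places boron on C1′ of the only conjugated alkene, methanol protonates the copper enolate before it can expel the allylic oxygen, and the chiral bisphosphine selects the enoate face that gives S at C1′; the α-epimers are of no consequence.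

Step 7
Reactants: 12 the β-boryl hydroxy ester
Product: 13 methyl (3S,5S,6E,10Z)-5-acetoxy-12-[(tert-butyldimethylsilyl)oxy]-2-formyl-6,10-dimethyl-3-(4,4,5,5-tetramethyl-1,3,2-dioxaborolan-2-yl)dodeca-6,10-dienoate (expected mainly as its hydrogen-bonded enol)
Conditions: (COCl)2, DMSO, CH2Cl2, −78 °C; Et3N, −78 → 0 °C
Reagents that add atoms: none
Why: Swern oxidation of the primary alcohol gives the α-formyl ester, whose enolisation erases the α-centre, while the secondary alkyl boronate is inert to activated DMSO.

Step 8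
Reactants: 13 the α-formyl ester
Product: 15 methyl (2Z,3S,5S,6E,10Z)-5-acetoxy-12-[(tert-butyldimethylsilyl)oxy]-2-{[(tert-butyldimethylsilyl)oxy]methylidene}-6,10-dimethyl-3-(4,4,5,5-tetramethyl-1,3,2-dioxaborolan-2-yl)dodeca-6,10-dienoate, via lithium enolate 14 (not isolated)
Conditions: LiN(SiMe3)2 (1.0 equiv), THF, −78 °C; TBSOTf (1.1 equiv), −78 → −40 °C
Reagents that add atoms: tert-butyldimethylsilyl trifluoromethanesulfonate, CC(C)(C)[Si](C)(C)OS(=O)(=O)C(F)(F)F
Why: Deprotonation of the 1,3-dicarbonyl (far more acidic than the acetate) gives chelate 14 with the formyl oxygen held cis to the ester carbonyl, and O-silylation of this chelate (chelation-controlled Z-selective enol derivatisation, as known for enol sulfonates of β-dicarbonyls) should fix the silyloxy group trans to C1′.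

Step 9
Reactants: 15 the α-chiral γ-silyloxy 2-(methoxycarbonyl)allyl boronate; 16 prenal
Product: 18 methyl (2E,5S,6E,10Z)-5-acetoxy-12-[(tert-butyldimethylsilyl)oxy]-2-[(1S,2R)-1-[(tert-butyldimethylsilyl)oxy]-2-hydroxy-4-methylpent-3-en-1-yl]-6,10-dimethyldodeca-2,6,10-trienoate, via borate ester 17 (not isolated)
Conditions: 16 (5 equiv), Sc(OTf)3 (5 mol %), 4 Å MS, toluene, −20 → 23 °C; aq NaHCO3
Reagents that add atoms: none
Why: Proposed new method: the boron of 15 takes up the carbonyl oxygen of 16 and the allyl unit is delivered through a closed six-membered chair (allylboration with allylic transposition), C4 bonding to the aldehyde carbon while the C1′–B bond is exchanged for the C3=C1′ double bond; Sc(OTf)3 is added because the ester and the enol oxygen make C4 a weak nucleophile and ester-bearing allylboronates are known to respond to Lewis acids. The closest known reactions are the aldehyde allylborations of 2-alkoxycarbonylallylboronates (which lead to α-methylene lactones) and of α-chiral E-γ-alkoxyallylboronates (which lead to anti diol monoethers); a reagent combining the ester, the γ-oxygen and the α-substituent has not been described. No ring closes in this step, ring A following in step 10. Both new stereocentres come from the one chair: the C2′ methylene on the boron-bearing carbon sits axial, since an equatorial place would eclipse the ester and crowd the pinacol methyls, and with boron and the new bond on the same face this fixes the attacked face of C4 (S) and the E geometry of C3=C1′, while the equatorial silyloxy group and the equatorial isobutenyl group of the aldehyde give the anti relation and R at C5. The step needs transfer through this single chair with γ-attack only; the S configuration at C1′ from step 6 and the enol ether geometry from step 8 (silyloxy trans to C1′, Z by the sequence rule) secure it, because an enol oxygen cis to C1′ would stand axial, 1,3 to the axial methylene, and would lead to the syn series.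

Step 10
Reactants: 18 the anti hydroxy ester
Product: 20 (3E,4S,5R)-3-[(3S,4E,8Z)-3-acetoxy-10-hydroxy-4,8-dimethyldeca-4,8-dien-1-ylidene]-4-hydroxy-5-(2-methylprop-1-en-1-yl)oxolan-2-one, via bis-silyl lactone 19 (not isolated)
Conditions: PPTS (0.2 equiv), toluene, 50 °C; evaporate; HF·pyridine, pyridine, THF, 0 → 23 °C
Reagents that add atoms: none
Why: Acid-catalysed 5-exo-trig transesterification of the C5 hydroxyl onto the methyl ester closes ring A without touching C4 or C5 (the anti adduct gives the trans lactone), and HF·pyridine then cleaves both silyl ethers while acetate and lactone survive.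

Step 11
Reactants: 20 the diol lactone; 21 angelic acid
Product: 23 the target, (2Z,6E,8S)-8-acetoxy-10-[(3E,4S,5R)-4-hydroxy-5-(2-methylprop-1-en-1-yl)-2-oxooxolan-3-ylidene]-3,7-dimethyldeca-2,6-dien-1-yl (2Z)-2-methylbut-2-enoate, via mixed anhydride 22 (not isolated)
Conditions: 21 (1.5 equiv), 2,4,6-trichlorobenzoyl chloride (1.5 equiv), Et3N (3 equiv), toluene, 23 °C; then 20, 23 → 40 °C
Reagents that add atoms: none
Why: Yamaguchi esterification through mixed anhydride 22 without DMAP, conditions that do not isomerise angelate to tiglate, should acylate the primary allylic alcohol far faster than the hindered secondary C4 hydroxyl.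

**Compound list**

1 | nerol, (2Z)-3,7-dimethylocta-2,6-dien-1-ol | OC/C=C(/C)CCC=C(C)C | starting material
2 | neryl TBS ether | CC(C)(C)[Si](C)(C)OC/C=C(/C)CCC=C(C)C | intermediate
3 | (2E,6Z)-8-[(tert-butyldimethylsilyl)oxy]-2,6-dimethylocta-2,6-dien-1-ol | CC(C)(C)[Si](C)(C)OC/C=C(/C)CC/C=C(\C)CO | intermediate
4 | (2E,6Z)-8-[(tert-butyldimethylsilyl)oxy]-2,6-dimethylocta-2,6-dienal | CC(C)(C)[Si](C)(C)OC/C=C(/C)CC/C=C(\C)C=O | intermediate
5 | allylboronic acid pinacol ester | C=CCB1OC(C)(C)C(C)(C)O1 | starting material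
6 | pinacol borate ester of alcohol 7 | CC(C)(C)[Si](C)(C)OC/C=C(/C)CC/C=C(\C)[C@H](CC=C)OB1OC(C)(C)C(C)(C)O1 | intermediate
7 | (4S,5E,9Z)-11-[(tert-butyldimethylsilyl)oxy]-5,9-dimethylundeca-1,5,9-trien-4-ol | CC(C)(C)[Si](C)(C)OC/C=C(/C)CC/C=C(\C)[C@H](CC=C)O | intermediate
8 | (4S,5E,9Z)-11-[(tert-butyldimethylsilyl)oxy]-5,9-dimethylundeca-1,5,9-trien-4-yl acetate | CC(C)(C)[Si](C)(C)OC/C=C(/C)CC/C=C(\C)[C@H](CC=C)OC(C)=O | intermediate
9 | methyl 2-(hydroxymethyl)acrylate | C=C(CO)C(=O)OC | starting material
10 | methyl (2E,5S,6E,10Z)-5-acetoxy-12-[(tert-butyldimethylsilyl)oxy]-2-(hydroxymethyl)-6,10-dimethyldodeca-2,6,10-trienoate | CC(C)(C)[Si](C)(C)OC/C=C(/C)CC/C=C(\C)[C@H](C/C=C(\CO)C(=O)OC)OC(C)=O | intermediate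
11 | bis(pinacolato)diboron | CC1(C)OB(OC1(C)C)B2OC(C)(C)C(C)(C)O2 | starting material
12 | methyl (3S,5S,6E,10Z)-5-acetoxy-12-[(tert-butyldimethylsilyl)oxy]-2-(hydroxymethyl)-6,10-dimethyl-3-(pinacolboryl)dodeca-6,10-dienoate, α-epimers | CC(C)(C)[Si](C)(C)OC/C=C(/C)CC/C=C(\C)[C@H](C[C@H](B1OC(C)(C)C(C)(C)O1)C(CO)C(=O)OC)OC(C)=O | intermediate
13 | methyl (3S,5S,6E,10Z)-5-acetoxy-12-[(tert-butyldimethylsilyl)oxy]-2-formyl-6,10-dimethyl-3-(pinacolboryl)dodeca-6,10-dienoate, drawn as the aldehyde tautomer | CC(C)(C)[Si](C)(C)OC/C=C(/C)CC/C=C(\C)[C@H](C[C@H](B1OC(C)(C)C(C)(C)O1)C(C=O)C(=O)OC)OC(C)=O | intermediate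
14 | lithium Z-enolate of 13 (formyl oxygen cis to the ester) | CC(C)(C)[Si](C)(C)OC/C=C(/C)CC/C=C(\C)[C@H](C[C@H](B1OC(C)(C)C(C)(C)O1)/C(C(=O)OC)=C/[O-])OC(C)=O.[Li+] | intermediate
15 | methyl (2Z,3S,5S,6E,10Z)-5-acetoxy-12-[(tert-butyldimethylsilyl)oxy]-2-{[(tert-butyldimethylsilyl)oxy]methylidene}-6,10-dimethyl-3-(pinacolboryl)dodeca-6,10-dienoate (key-step precursor) | CC(C)(C)[Si](C)(C)OC/C=C(/C)CC/C=C(\C)[C@H](C[C@H](B1OC(C)(C)C(C)(C)O1)/C(C(=O)OC)=C/O[Si](C)(C)C(C)(C)C)OC(C)=O | intermediate
16 | prenal, 3-methylbut-2-enal | CC(C)=CC=O | starting material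
17 | pinacol borate ester of 18 | CC(C)(C)[Si](C)(C)OC/C=C(/C)CC/C=C(\C)[C@H](C/C=C(/C(=O)OC)[C@H](O[Si](C)(C)C(C)(C)C)[C@H](OB1OC(C)(C)C(C)(C)O1)C=C(C)C)OC(C)=O | intermediate
18 | methyl (2E,5S,6E,10Z)-5-acetoxy-12-[(tert-butyldimethylsilyl)oxy]-2-[(1S,2R)-1-[(tert-butyldimethylsilyl)oxy]-2-hydroxy-4-methylpent-3-en-1-yl]-6,10-dimethyldodeca-2,6,10-trienoate (key-step product) | CC(C)(C)[Si](C)(C)OC/C=C(/C)CC/C=C(\C)[C@H](C/C=C(/C(=O)OC)[C@H](O[Si](C)(C)C(C)(C)C)[C@H](O)C=C(C)C)OC(C)=O | intermediate
19 | (3E,4S,5R)-3-[(3S,4E,8Z)-3-acetoxy-10-[(tert-butyldimethylsilyl)oxy]-4,8-dimethyldeca-4,8-dien-1-ylidene]-4-[(tert-butyldimethylsilyl)oxy]-5-(2-methylprop-1-en-1-yl)oxolan-2-one | CC(C)(C)[Si](C)(C)OC/C=C(/C)CC/C=C(\C)[C@H](C/C=C1/C(=O)O[C@H](C=C(C)C)[C@H]1O[Si](C)(C)C(C)(C)C)OC(C)=O | intermediate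
20 | (3E,4S,5R)-3-[(3S,4E,8Z)-3-acetoxy-10-hydroxy-4,8-dimethyldeca-4,8-dien-1-ylidene]-4-hydroxy-5-(2-methylprop-1-en-1-yl)oxolan-2-one | OC/C=C(/C)CC/C=C(\C)[C@H](C/C=C1/C(=O)O[C@H](C=C(C)C)[C@H]1O)OC(C)=O | intermediate
21 | angelic acid, (2Z)-2-methylbut-2-enoic acid | C/C=C(/C)C(=O)O | starting material
22 | angelic 2,4,6-trichlorobenzoic anhydride | C/C=C(/C)C(=O)OC(=O)c1c(Cl)cc(Cl)cc1Cl | intermediate
23 | CNP0201198.1, (2Z,6E,8S)-8-acetoxy-10-[(3E,4S,5R)-4-hydroxy-5-(2-methylprop-1-en-1-yl)-2-oxooxolan-3-ylidene]-3,7-dimethyldeca-2,6-dien-1-yl (2Z)-2-methylbut-2-enoate | C/C=C(/C)C(=O)OC/C=C(/C)CC/C=C(\C)[C@H](C/C=C1/C(=O)O[C@H](C=C(C)C)[C@H]1O)OC(C)=O | target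

**Step count and risks**

Total step count: 11. Longest linear sequence: 11 steps (nerol 1 to target 23).

Steps most likely to fail:

1. Step 9 (proposed new method). The push–pull allyl unit may not transfer at all, the Lewis acid may strip the silyl enol ether before transfer, or part of the reaction may run through the chair with C2′ equatorial and erode both the alkene geometry and the chirality relay. Fallback with known reactions only, setting out from prenal 16 and acetate 8 and returning at diol 20: ring A is built first and joined to the chain by metathesis. (R)-Oxynitrilase-catalysed addition of HCN to 16 should give (R)-2-hydroxy-4-methylpent-3-enenitrile F1. Silylation (TBSCl, imidazole) gives (R)-2-[(tert-butyldimethylsilyl)oxy]-4-methylpent-3-enenitrile F2, and i-Bu2AlH reduction with hydrolysis gives (R)-2-[(tert-butyldimethylsilyl)oxy]-4-methylpent-3-enal F3. Addition of the α-(methoxycarbonyl)vinylaluminium reagent made from methyl propiolate and i-Bu2AlH/HMPA (a Baylis–Hillman-type adduct by vinylalumination, under Felkin–Anh control) should give the anti adduct methyl (3S,4R)-4-[(tert-butyldimethylsilyl)oxy]-3-hydroxy-6-methyl-2-methylidenehept-5-enoate F4. HF in MeCN removes the silyl group with lactonisation to (4S,5R)-4-hydroxy-3-methylidene-5-(2-methylprop-1-en-1-yl)oxolan-2-one F5. Cross-metathesis of F5 with 8 (second-generation Hoveyda–Grubbs catalyst, CH2Cl2, 40 °C) should give (3E,4S,5R)-3-[(3S,4E,8Z)-3-acetoxy-10-[(tert-butyldimethylsilyl)oxy]-4,8-dimethyldeca-4,8-dien-1-ylidene]-4-hydroxy-5-(2-methylprop-1-en-1-yl)oxolan-2-one F6. HF·pyridine then gives 20, and step 11 follows.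

2. Step 6. Boryl transfer to the trisubstituted, α-branched enoate may be slow or poorly face-selective, and the copper enolate may expel the allylic oxygen instead of being protonated. Fallback, setting out from 10 and returning at 13: the alcohol is oxidised first. MnO2 converts 10 into methyl (2E,5S,6E,10Z)-5-acetoxy-12-[(tert-butyldimethylsilyl)oxy]-2-formyl-6,10-dimethyldodeca-2,6,10-trienoate F7. Its doubly activated C3=C1′ bond should take up boron from 11 with the same chiral copper catalyst (ligand hand again chosen for S at C1′) at −78 °C, and the chelated enolate, which has nothing to eliminate, gives 13 on work-up; steps 6 and 7 are both replaced.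

3. Step 5. Self-metathesis of 8 may outrun the slow cross reaction with the 1,1-disubstituted acrylate, and the catalyst may decompose on the free allylic alcohol. Fallback, setting out from 8 and returning at 12: cross-metathesis with methyl acrylate, a well-behaved partner, gives methyl (2E,5S,6E,10Z)-5-acetoxy-12-[(tert-butyldimethylsilyl)oxy]-6,10-dimethyldodeca-2,6,10-trienoate F8. Copper-catalysed conjugate borylation of this β-monosubstituted enoate with the step 6 ligand (the enantiomer that delivers S at C1′ on this substrate) under aprotic conditions, with the copper enolate intercepted by monomeric formaldehyde (borylative aldol), should give 12 directly; steps 5 and 6 are both replaced.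

**Further compounds**

F1 | step 9 | (R)-2-hydroxy-4-methylpent-3-enenitrile | N#C[C@H](O)C=C(C)C
F2 | step 9 | (R)-2-[(tert-butyldimethylsilyl)oxy]-4-methylpent-3-enenitrile | N#C[C@H](O[Si](C)(C)C(C)(C)C)C=C(C)C
F3 | step 9 | (R)-2-[(tert-butyldimethylsilyl)oxy]-4-methylpent-3-enal | O=C[C@H](O[Si](C)(C)C(C)(C)C)C=C(C)C
F4 | step 9 | methyl (3S,4R)-4-[(tert-butyldimethylsilyl)oxy]-3-hydroxy-6-methyl-2-methylidenehept-5-enoate | C=C(C(=O)OC)[C@H](O)[C@H](O[Si](C)(C)C(C)(C)C)C=C(C)C
F5 | step 9 | (4S,5R)-4-hydroxy-3-methylidene-5-(2-methylprop-1-en-1-yl)oxolan-2-one | C=C1C(=O)O[C@H](C=C(C)C)[C@H]1O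
F6 | step 9 | (3E,4S,5R)-3-[(3S,4E,8Z)-3-acetoxy-10-[(tert-butyldimethylsilyl)oxy]-4,8-dimethyldeca-4,8-dien-1-ylidene]-4-hydroxy-5-(2-methylprop-1-en-1-yl)oxolan-2-one | CC(C)(C)[Si](C)(C)OC/C=C(/C)CC/C=C(\C)[C@H](C/C=C1/C(=O)O[C@H](C=C(C)C)[C@H]1O)OC(C)=O
F7 | step 6 | methyl (2E,5S,6E,10Z)-5-acetoxy-12-[(tert-butyldimethylsilyl)oxy]-2-formyl-6,10-dimethyldodeca-2,6,10-trienoate | CC(C)(C)[Si](C)(C)OC/C=C(/C)CC/C=C(\C)[C@H](C/C=C(\C=O)C(=O)OC)OC(C)=O
F8 | step 5 | methyl (2E,5S,6E,10Z)-5-acetoxy-12-[(tert-butyldimethylsilyl)oxy]-6,10-dimethyldodeca-2,6,10-trienoate | CC(C)(C)[Si](C)(C)OC/C=C(/C)CC/C=C(\C)[C@H](C/C=C/C(=O)OC)OC(C)=O
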